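## Analysis of the target

The target is a dihydroflavonol: a chroman-4-one whose ring A (C4a–C8a) is substituted everywhere except C8 (5-OMe, 6-geranyl, 7-OH) and whose ring C carries the C4 ketone, the C3 hydroxyl and, at C2, ring B (4-hydroxyphenyl). It has two stereocentres, C2 (R) and C3 (R), which are neighbours and trans, with the aryl group and the hydroxyl both equatorial on the half-chair of ring C; the geranyl chain adds one (E)-trisubstituted alkene. The α-ketol is the fragile part: C3 is enolisable, and once the 4'-phenol is free, base opens ring C at O1–C2, which epimerises C2, contracts the ring or, with air, leads to the flavonol. The geranyl chain rules out hydrogenolysis and strong acid, above all while the neighbouring C7 phenol is free, because its first alkene then closes a further pyran ring onto that oxygen. Ring A is the second problem: three phenolic oxygens must be told apart, and the one that stays methylated (O5) is the most hindered, wedged between the geranyl group and C4a. The synthesis is hard because the trans C2/C3 pair has to be made in the absolute sense with no resident stereocentre to direct it, on a molecule that tolerates acid, base and oxidants poorly. The plan rests on ring C: O1, C8a, C4a and C4 form a 1-oxadiene (an ortho-quinone methide at the oxidation level of a salicylaldehyde), and C2=C3, with the aryl group on C2 and an oxygen on C3, is an enol ester, so forming O1–C2 and C3–C4 closes ring C and sets both stereocentres in one event.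

## Retrosynthetic reasoning

**19 ⇒ 18.** The last disconnection cuts three O–Si bonds. All hydroxyl groups of 18 are masked as silyl ethers so that a single buffered fluoride treatment frees them. Acid (geranyl next to the C7 phenol), hydrogenolysis (alkenes) and base (α-ketol with free phenols) are thereby all avoided at the most sensitive stage.

**18 ⇒ 17 ⇒ 16.** The C4 carbonyl is traced back through the C4 alcohol 17 to the C4 methyl ether 16. C4 is a stereocentre in these compounds, but both epimers converge on the ketone. The ketone is installed late because C4 is the electrophilic carbon of the ring-forming step and leaves that step as a benzylic methyl ether. The ether is flanked by O1, O5 and O7 in ortho and para positions, so it ionises under very mild acid, and the forward steps are a solvolysis followed by a neutral oxidation.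

**16 ⇒ 15 ⇒ 14.** The C3 oxygen leaves the ring-forming step as an acetate, and here it is exchanged for a silyl ether before C4 is touched. An ester at C3 would take part in the ionisation at C4: its carbonyl oxygen would bridge to C4, and hydrolysis of the bridged ion at the acyl carbon would spread the acetyl group over O3 and O4. The wrong hydroxyl would then be oxidised. A basic deacetylation next to the finished ketone would also endanger C2 and C3. The exchange costs one extra step; in return the silyl ether cannot bridge and falls in the final deprotection.

**14 ⇒ 7 + 10 + 11.** This is the central disconnection. It cuts O1–C2 and C3–C4 of ring C and the C4–OMe bond. It is made here because it is the only cut that removes the ring and both stereocentres together, divides the molecule into two halves of similar size, and uses the ring A aldehyde carbon directly as C4. In the forward direction, aldehyde 7 and orthoformate 11 give acetal 12, which ionises to the protonated form of the 4-methoxy ortho-quinone methide 13. The enol acetate 10 must then add with its oxygen-bearing carbon to C4, and the phenol oxygen must close onto the benzylic carbon. The reaction has to give the 2,3-trans ring and, under a chiral phosphoric acid, one enantiomer.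

**7 ⇒ 6 ⇒ 5 ⇒ 4 ⇒ 3.** The three O-substituents of 7 are removed one after another (O–CH3, the methoxymethyl group, O–Si). The order follows the intrinsic reactivity of 3. The phenol para to the aldehyde is the only one not hydrogen-bonded to it and is silylated first (4). Of the two chelated phenols, the one flanked by H takes the temporary acetal (5). The last one, between the geranyl group and the aldehyde, is then methylated (6). Mild acid removes the acetal (7). At no point does the geranyl group face acid with a free phenol next to it.

**3 ⇒ 1 + 2.** The aryl–geranyl bond is cut. The forward reaction is the C-alkylation of the phenoxide of 1 with bromide 2. C3 and C5 of 1 are equivalent, so mono-alkylation has only one outcome.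

**10 ⇒ 9 ⇒ 8.** The enol ester C–O bond is traced to the acyl–alkenyl bond of the (E)-enone 9 (oxygen insertion with migration of the alkenyl group), and 9 to the commercial phenol 8. The (E)-geometry of 10 is thus taken from a purchased alkene and not from an enolisation.

## Alternatives that were turned down

**Alternative 1: three-component carbenoid/aldol route.**
- Disconnection: C2–C3 and C3–O of an open-chain α,β-dihydroxy ketone; ring C stays open at O1–C2.
- Forward key step: Rh2(OAc)4 decomposes the ring A diazoketone A2, the carbenoid takes up water A4, and the resulting oxonium ylide (enol) is intercepted by the aldehyde A3 under a chiral phosphoric acid to give the diol A1.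
- For it: the C4 ketone and the free C3 hydroxyl arrive at their final oxidation level, so no adjustment at C4 and no protecting-group exchange at C3 are needed. The reaction family is established for aryl diazoacetates. On redox economy and closeness to precedent it is stronger than the chosen route.
- Against it for this target:
  - An electrophilic rhodium carbenoid is generated in a molecule with two trisubstituted alkenes and two ortho ether oxygens. Capture of the carbenoid by the ortho ether oxygen, followed by an alkyl shift, closes a five-membered ring and is the usual fate of ortho-alkoxyaryl diazoketones. Cyclopropanation of a geranyl alkene of a second molecule also competes with the attack of A4.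
  - Ring C is still open in A1. The benzylic hydroxyl of A1 has the configuration that O1 has in the target, so closure needs net retention at C2 (an SN1 closure or a double inversion), not a simple Mitsunobu inversion.
  - A2 has to be made from the hindered ring A carboxylic acid.
- Comparison: the step count is about the same. The chosen route closes the ring and sets both centres in one operation from an aldehyde that needs no activation, and it has no carbenoid near the geranyl chain.

**Alternative 2: polyketide-type Claisen cyclisation.**
- Disconnection: C4a–C5 of ring A; the benzene ring is folded from an acyclic chain.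
- Forward key step: Mg(OMe)2-mediated Claisen cyclisation of the triketo ester A6, whose doubly activated methylene attacks the ester carbon, to give the chalcone A5.
- For it: it is biomimetic. The geranyl group is placed by alkylation of a β-keto ester, which is cleaner and regiochemically more secure than the phenoxide C-alkylation of step 1; on that point it is at least as good as the chosen route.
- Against it for this target:
  - The main bond-forming effort goes into a benzene ring that can be bought with its three oxygens and its carbonyl carbon in place.
  - A6 is a sensitive tetracarbonyl compound that needs several dianion acylations. Its cyclisation can also close in the aldol sense, and the ester to be attacked sits next to the geranyl-bearing carbon.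
  - A5 has three free phenols, so the differentiation problem (methylating the one between the geranyl and acyl groups) is untouched and now has to be solved beside an enone that cyclises. Closure through the wrong ortho phenol would put the geranyl group on C8.
  - Neither stereocentre is addressed; an asymmetric epoxidation/cyclisation sequence would have to follow.
- Comparison: it is longer and stereochemically empty. The chosen route gets ring A from a commercial aldehyde in five simple steps and spends its key step on C2 and C3.

**Alternative 3: photochemical vinylketene benzannulation.**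
- Disconnection: four bonds of ring A (C8a–C8, C6–C7, C5–C6, C4a–C8a).
- Forward key step: irradiation of the diazo enone A8 causes a Wolff rearrangement to a vinylketene, which adds the siloxyalkyne A9 in a [2+2] reaction. Ring opening of the cyclobutenone and 6π electrocyclisation give the phenol A7.
- For it: A7 carries the three oxygens already differentiated (methyl ether from A8, silyl ether from A9, free phenol from the ketene carbon) and the geranyl group on the correct carbon. One ortho-formylation would turn it into 7. The chosen route pays for the same result with four protecting-group operations whose regiochemistry rests on sterics, so on this point alternative 3 is stronger.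
- Against it for this target:
  - A8 is an α-alkyl diazoketone that is also a 2-methoxy enone and carries the geranyl chain on the diazo carbon. It needs its own multistep synthesis, and on irradiation a 1,2-hydrogen shift from the adjacent CH2 competes with the Wolff rearrangement.
  - A9 is a moisture-sensitive ynol ether.
  - The formylation of A7 must distinguish the two positions ortho to the phenol.
  - None of the stereocentres is touched, so the sequence is only another way to reach 7.
- Comparison: it is not shorter than steps 1–5 and uses specialised photochemistry, whereas the chosen strategy reaches 7 with commodity reagents and keeps the one uncertain step for the stereocentres.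

Key step: step 8

## Remarks before the route

- Abbreviations: geranyl = (2E)-3,7-dimethylocta-2,6-dien-1-yl; TIPS = triisopropylsilyl; TBS = tert-butyldimethylsilyl; MOM = methoxymethyl; DBU = 1,8-diazabicyclo[5.4.0]undec-7-ene.
- Assumption: the enantiomer of the phosphoric acid in step 8 is the one that delivers (2R,3S)-14. The sense of induction of this new reaction cannot be derived from a precedent.
- Descriptors: in the chromans 14–17, C3 is (S) because C2 outranks the sp3 carbon C4. The same spatial arrangement is (R) once C4 is a carbonyl (18, 19). Nothing is inverted on the way.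

## Route

Step 1
Reactants: 1 2,4,6-trihydroxybenzaldehyde; 2 geranyl bromide
Product: 3 3-geranyl-2,4,6-trihydroxybenzaldehyde
Conditions: 1 (2 equiv), DBU (1 equiv), THF, 0 °C → rt
Reagents that add atoms: none
Why: C-alkylation of a phloroglucinol-type phenoxide with a soft allylic bromide (amidine base, weakly polar solvent favour C- over O-attack); C3 and C5 of 1 are equivalent, so only one mono-C-geranyl product can form, the excess of 1 should hold back double alkylation, and SN2 at the primary allylic carbon keeps the (E)-alkene.

Step 2
Reactants: 3 3-geranyl-2,4,6-trihydroxybenzaldehyde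
Product: 4 3-geranyl-2,6-dihydroxy-4-(triisopropylsilyloxy)benzaldehyde
Conditions: TIPSCl (1.05 equiv), imidazole, DMF, 0 °C
Reagents that add atoms: triisopropylsilyl chloride, CC(C)[Si](Cl)(C(C)C)C(C)C
Why: Selective O-silylation: the C4 hydroxyl is the only phenol not held in a hydrogen bond to the aldehyde and, being para to it, the most acidic, so one equivalent of silyl chloride should go there; the bulky TIPS ether is chosen to last to the final step.

Step 3
Reactants: 4 3-geranyl-2,6-dihydroxy-4-(triisopropylsilyloxy)benzaldehyde
Product: 5 3-geranyl-2-hydroxy-6-(methoxymethoxy)-4-(triisopropylsilyloxy)benzaldehyde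
Conditions: MOMCl (1.2 equiv), i-Pr2NEt, CH2Cl2, 0 °C → rt
Reagents that add atoms: chloromethyl methyl ether, COCCl
Why: O-alkylation with a chloromethyl ether under amine base: only one of the two ortho phenols can be chelated to the aldehyde at a time, the one flanked by H (C6) is accessible whereas the C2 phenol is buttressed by the geranyl CH2, and after the first etherification the remaining phenol is locked in the chelate and should not react further.

Step 4
Reactants: 5 3-geranyl-2-hydroxy-6-(methoxymethoxy)-4-(triisopropylsilyloxy)benzaldehyde
Product: 6 3-geranyl-2-methoxy-6-(methoxymethoxy)-4-(triisopropylsilyloxy)benzaldehyde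
Conditions: MeI, K2CO3, acetone, 50 °C
Reagents that add atoms: iodomethane, CI
Why: Williamson O-methylation of the only remaining phenol; its potassium phenoxide, although chelated and hindered, is alkylated by the small methyl iodide, and the aryl TIPS ether and the MOM acetal are expected to tolerate K2CO3 in dry acetone.

Step 5
Reactants: 6 3-geranyl-2-methoxy-6-(methoxymethoxy)-4-(triisopropylsilyloxy)benzaldehyde
Product: 7 3-geranyl-6-hydroxy-2-methoxy-4-(triisopropylsilyloxy)benzaldehyde
Conditions: 2 M aq. HCl, THF–MeOH, rt
Reagents that add atoms: none
Why: Acid hydrolysis of the aryl MOM acetal, the most acid-labile group present and activated by the ortho carbonyl; the aryl TIPS ether and the methyl ether are stable to dilute aqueous acid, and the geranyl group is flanked by two ether oxygens, so no phenol can add to its alkene.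

Step 6
Reactants: 8 (E)-4-(4-hydroxyphenyl)but-3-en-2-one
Product: 9 (E)-4-[4-(triisopropylsilyloxy)phenyl]but-3-en-2-one
Conditions: TIPSCl, imidazole, DMF, rt
Reagents that add atoms: triisopropylsilyl chloride, CC(C)[Si](Cl)(C(C)C)C(C)C
Why: Silylation of the only hydroxyl group; the silyl ether keeps the para oxygen a strong donor for step 8 and is removed together with the other silyl groups at the end.

Step 7
Reactants: 9 (E)-4-[4-(triisopropylsilyloxy)phenyl]but-3-en-2-one
Product: 10 (E)-2-[4-(triisopropylsilyloxy)phenyl]ethenyl acetate
Conditions: dibenzyl diselenide (5 mol %), 30% aq. H2O2, MeCN, rt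
Reagents that add atoms: hydrogen peroxide, OO
Why: Baeyer–Villiger oxidation of an α,β-unsaturated methyl ketone: the perseleninic acid formed in the flask adds to the carbonyl group and the alkenyl group migrates in preference to methyl with retention of the double-bond geometry, so the (E)-enol acetate should be obtained without any enolisation step.

Step 8
Reactants: 7 3-geranyl-6-hydroxy-2-methoxy-4-(triisopropylsilyloxy)benzaldehyde; 10 (E)-2-[4-(triisopropylsilyloxy)phenyl]ethenyl acetate; 11 trimethyl orthoformate
Product: 14 (2R,3S)-6-geranyl-4,5-dimethoxy-7-(triisopropylsilyloxy)-2-[4-(triisopropylsilyloxy)phenyl]chroman-3-yl acetate as the 2,3-trans C4 epimers, via dimethyl acetal 12 (not isolated), via methoxy ortho-quinone methide 13 (not isolated)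
Conditions: 3,3'-bis(2,4,6-triisopropylphenyl)-1,1'-binaphthyl-2,2'-diyl hydrogen phosphate (10 mol %, the antipode that gives 14), 10 (2 equiv), 11 (3 equiv), 5 Å molecular sieves, CH2Cl2, −20 °C → rt
Reagents that add atoms: none
Why: Proposed new method: the phosphoric acid first converts 7 and 11 into acetal 12, which loses methanol to the O-protonated form of 13, a 2,4,6-trioxygenated benzylic oxocarbenium ion held as a contact ion pair by the chiral phosphate, which also hydrogen-bonds the C8a phenol. The acetoxy-bearing carbon of 10 adds to C4 (bond C3–C4), because only this orientation places the developing charge on the para-silyloxybenzylic carbon C2, where the neighbouring ester carbonyl oxygen bridges it as a 1,3-dioxolan-2-ylium ion with the aryl group and C4 trans on the five-membered ring. The C8a phenol oxygen, deprotonated by the phosphate, opens this ion at C2 anti to the bridging oxygen; ring C is thus closed by a 6-exo-tet displacement (the C2–O bond that breaks lies outside the new ring), and the overall change is a formal inverse-demand hetero-[4+2] addition of the ortho-quinone methide. The closest known reactions are the acid-catalysed three-component condensation of salicylaldehydes, orthoformates and styrenes to 4-alkoxy-2-arylchromans and the chiral phosphoric acid catalysed [4+2] additions of ortho-quinone methides to styrenes, enol ethers and enamides; an enol ester as the two-carbon partner under chiral anion control has no precedent. C3 is set in the C–C bond formation by the face of 10 that the ion pair exposes (catalyst control, the only source of absolute configuration); C2 follows from C3 through the anti opening of the bridged ion or, in the concerted limit, through suprafacial addition to the (E)-alkene, both of which give the 2,3-trans ring; C4 is not controlled and is erased in step 12. The step needs regioselectivity, which the para-oxygenated aryl group secures, and chemoselectivity for 10 over the two geranyl alkenes and over methanol, for which 10 is used in excess, the sieves take up methanol, and the geranyl chain has no free ortho phenol and cannot reach C4.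

Step 9
Reactants: 14 (2R,3S)-6-geranyl-4,5-dimethoxy-7-(triisopropylsilyloxy)-2-[4-(triisopropylsilyloxy)phenyl]chroman-3-yl acetate (C4 epimers)
Product: 15 (2R,3S)-6-geranyl-4,5-dimethoxy-7-(triisopropylsilyloxy)-2-[4-(triisopropylsilyloxy)phenyl]chroman-3-ol (C4 epimers)
Conditions: i-Bu2AlH (3 equiv), CH2Cl2, −78 °C; aq. KNaC4H4O6
Reagents that add atoms: none
Why: Reductive cleavage of the acetate (ester to alcohol with an aluminium hydride at low temperature); the aryl silyl ethers, the benzylic methyl ether and the alkenes do not react, no alkoxide base is present that could strip the aryl silyl ethers, and C2 and C3 are not touched.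

Step 10
Reactants: 15 (2R,3S)-6-geranyl-4,5-dimethoxy-7-(triisopropylsilyloxy)-2-[4-(triisopropylsilyloxy)phenyl]chroman-3-ol (C4 epimers)
Product: 16 (2R,3S)-3-(tert-butyldimethylsilyloxy)-6-geranyl-4,5-dimethoxy-7-(triisopropylsilyloxy)-2-[4-(triisopropylsilyloxy)phenyl]chroman (C4 epimers)
Conditions: TBSCl, imidazole, 4-(dimethylamino)pyridine (cat.), DMF, 40 °C
Reagents that add atoms: tert-butyldimethylsilyl chloride, CC(C)(C)[Si](C)(C)Cl
Why: Silyl ether formation at the equatorial secondary C3 hydroxyl without any Lewis acid that could ionise C4; unlike the acetate, the TBS ether cannot bridge to a C4 cation, it tolerates step 11 and falls with the aryl silyl ethers in step 13.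

Step 11
Reactants: 16 (2R,3S)-3-(tert-butyldimethylsilyloxy)-6-geranyl-4,5-dimethoxy-7-(triisopropylsilyloxy)-2-[4-(triisopropylsilyloxy)phenyl]chroman (C4 epimers)
Product: 17 (2R,3S)-3-(tert-butyldimethylsilyloxy)-6-geranyl-5-methoxy-7-(triisopropylsilyloxy)-2-[4-(triisopropylsilyloxy)phenyl]chroman-4-ol (C4 epimers)
Conditions: pyridinium p-toluenesulfonate (0.2 equiv), acetone–H2O (5:1), rt
Reagents that add atoms: water, O
Why: SN1 solvolysis of a benzylic methyl ether: O1, O5 and O7 stand ortho and para to C4 and stabilise the cation so well that a pyridinium acid should suffice, and water in large excess captures it; either C4 epimer is acceptable, and the silyl ethers and the geranyl chain are stable at this acidity.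

Step 12
Reactants: 17 (2R,3S)-3-(tert-butyldimethylsilyloxy)-6-geranyl-5-methoxy-7-(triisopropylsilyloxy)-2-[4-(triisopropylsilyloxy)phenyl]chroman-4-ol (C4 epimers)
Product: 18 (2R,3R)-3-(tert-butyldimethylsilyloxy)-6-geranyl-5-methoxy-7-(triisopropylsilyloxy)-2-[4-(triisopropylsilyloxy)phenyl]chroman-4-one
Conditions: Dess–Martin periodinane, NaHCO3, CH2Cl2, 0 °C → rt
Reagents that add atoms: none
Why: Dess–Martin oxidation of the benzylic secondary alcohol; the buffered, neutral conditions leave the alkenes, the silyl ethers and the now enolisable C3 centre alone, and both C4 epimers converge on one ketone.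

Step 13
Reactants: 18 (2R,3R)-3-(tert-butyldimethylsilyloxy)-6-geranyl-5-methoxy-7-(triisopropylsilyloxy)-2-[4-(triisopropylsilyloxy)phenyl]chroman-4-one
Product: 19 (2R,3R)-6-geranyl-3,7-dihydroxy-2-(4-hydroxyphenyl)-5-methoxychroman-4-one
Conditions: Bu4NF, AcOH (1:1), THF, 0 °C → rt
Reagents that add atoms: none
Why: Fluoride cleavage of the three Si–O bonds (two aryl TIPS ethers, one secondary TBS ether); acetic acid protonates the phenoxides and the alkoxide as they form, so ring C should not open and C2 and C3 should keep their configuration, and the geranyl chain next to the freed C7 phenol sees no strong acid.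

## Compound list

1 | 2,4,6-trihydroxybenzaldehyde | O=Cc1c(O)cc(O)cc1O | starting material
2 | geranyl bromide, (2E)-1-bromo-3,7-dimethylocta-2,6-diene | BrC/C=C(\C)CCC=C(C)C | starting material
3 | 3-geranyl-2,4,6-trihydroxybenzaldehyde | O=Cc1c(O)cc(O)c(C/C=C(\C)CCC=C(C)C)c1O | intermediate
4 | 3-geranyl-2,6-dihydroxy-4-(triisopropylsilyloxy)benzaldehyde | O=Cc1c(O)cc(O[Si](C(C)C)(C(C)C)C(C)C)c(C/C=C(\C)CCC=C(C)C)c1O | intermediate
5 | 3-geranyl-2-hydroxy-6-(methoxymethoxy)-4-(triisopropylsilyloxy)benzaldehyde | O=Cc1c(OCOC)cc(O[Si](C(C)C)(C(C)C)C(C)C)c(C/C=C(\C)CCC=C(C)C)c1O | intermediate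
6 | 3-geranyl-2-methoxy-6-(methoxymethoxy)-4-(triisopropylsilyloxy)benzaldehyde | COc1c(C/C=C(\C)CCC=C(C)C)c(O[Si](C(C)C)(C(C)C)C(C)C)cc(OCOC)c1C=O | intermediate
7 | 3-geranyl-6-hydroxy-2-methoxy-4-(triisopropylsilyloxy)benzaldehyde | COc1c(C/C=C(\C)CCC=C(C)C)c(O[Si](C(C)C)(C(C)C)C(C)C)cc(O)c1C=O | intermediate
8 | (E)-4-(4-hydroxyphenyl)but-3-en-2-one | CC(=O)/C=C/c1ccc(O)cc1 | starting material
9 | (E)-4-[4-(triisopropylsilyloxy)phenyl]but-3-en-2-one | CC(=O)/C=C/c1ccc(O[Si](C(C)C)(C(C)C)C(C)C)cc1 | intermediate
10 | (E)-2-[4-(triisopropylsilyloxy)phenyl]ethenyl acetate | CC(=O)O/C=C/c1ccc(O[Si](C(C)C)(C(C)C)C(C)C)cc1 | intermediate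
11 | trimethyl orthoformate | COC(OC)OC | starting material
12 | 2-(dimethoxymethyl)-4-geranyl-3-methoxy-5-(triisopropylsilyloxy)phenol | COc1c(C/C=C(\C)CCC=C(C)C)c(O[Si](C(C)C)(C(C)C)C(C)C)cc(O)c1C(OC)OC | intermediate
13 | 4-geranyl-3-methoxy-2-(methoxymethylidene)-5-(triisopropylsilyloxy)cyclohexa-3,5-dien-1-one (reacts in its O-protonated form) | COC=C1C(=O)C=C(O[Si](C(C)C)(C(C)C)C(C)C)C(C/C=C(\C)CCC=C(C)C)=C1OC | intermediate
14 | (2R,3S)-6-geranyl-4,5-dimethoxy-7-(triisopropylsilyloxy)-2-[4-(triisopropylsilyloxy)phenyl]chroman-3-yl acetate, 2,3-trans, C4 epimers | COc1c(C/C=C(\C)CCC=C(C)C)c(O[Si](C(C)C)(C(C)C)C(C)C)cc2c1C(OC)[C@H](OC(C)=O)[C@@H](c1ccc(O[Si](C(C)C)(C(C)C)C(C)C)cc1)O2 | intermediate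
15 | (2R,3S)-6-geranyl-4,5-dimethoxy-7-(triisopropylsilyloxy)-2-[4-(triisopropylsilyloxy)phenyl]chroman-3-ol, C4 epimers | COc1c(C/C=C(\C)CCC=C(C)C)c(O[Si](C(C)C)(C(C)C)C(C)C)cc2c1C(OC)[C@H](O)[C@@H](c1ccc(O[Si](C(C)C)(C(C)C)C(C)C)cc1)O2 | intermediate
16 | (2R,3S)-3-(tert-butyldimethylsilyloxy)-6-geranyl-4,5-dimethoxy-7-(triisopropylsilyloxy)-2-[4-(triisopropylsilyloxy)phenyl]chroman, C4 epimers | COc1c(C/C=C(\C)CCC=C(C)C)c(O[Si](C(C)C)(C(C)C)C(C)C)cc2c1C(OC)[C@H](O[Si](C)(C)C(C)(C)C)[C@@H](c1ccc(O[Si](C(C)C)(C(C)C)C(C)C)cc1)O2 | intermediate
17 | (2R,3S)-3-(tert-butyldimethylsilyloxy)-6-geranyl-5-methoxy-7-(triisopropylsilyloxy)-2-[4-(triisopropylsilyloxy)phenyl]chroman-4-ol, C4 epimers | COc1c(C/C=C(\C)CCC=C(C)C)c(O[Si](C(C)C)(C(C)C)C(C)C)cc2c1C(O)[C@H](O[Si](C)(C)C(C)(C)C)[C@@H](c1ccc(O[Si](C(C)C)(C(C)C)C(C)C)cc1)O2 | intermediate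
18 | (2R,3R)-3-(tert-butyldimethylsilyloxy)-6-geranyl-5-methoxy-7-(triisopropylsilyloxy)-2-[4-(triisopropylsilyloxy)phenyl]chroman-4-one | COc1c(C/C=C(\C)CCC=C(C)C)c(O[Si](C(C)C)(C(C)C)C(C)C)cc2c1C(=O)[C@H](O[Si](C)(C)C(C)(C)C)[C@@H](c1ccc(O[Si](C(C)C)(C(C)C)C(C)C)cc1)O2 | intermediate
19 | (2R,3R)-6-geranyl-3,7-dihydroxy-2-(4-hydroxyphenyl)-5-methoxychroman-4-one | COc1c(C/C=C(\C)CCC=C(C)C)c(O)cc2c1C(=O)[C@H](O)[C@@H](c1ccc(O)cc1)O2 | target

## Step count and risk

Total step count: 13. Longest linear sequence: 11 steps (steps 1–5 and 8–13); steps 6 and 7 form the second branch.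

**Step 8 (the step marked as a proposed new method).**
- What may go wrong: the carbon–carbon bond may fail to form, because the trioxygenated oxocarbenium ion is strongly stabilised and the attacked carbon of 10 carries an electron-withdrawing acyloxy group. Chemoselectivity may be lost through capture of the cation by a geranyl alkene of a second molecule or by methanol, or through acetyl transfer from the enol ester. Facial discrimination may be poor, because 10 offers the phosphate no hydrogen-bond handle. The product may also lose its C4 methoxy group and H3 under the acid.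
- Fallback (known chemistry), from 6 back to the route at 19:
  - Addition of MeMgBr (THF, −78 °C) to 6 gives the methyl carbinol F1, and Dess–Martin oxidation gives the acetophenone F2.
  - The lithium enolate of F2 (LiN(SiMe3)2, THF, −78 °C) is condensed with 4-(triisopropylsilyloxy)benzaldehyde F3, and the aldol adduct is dehydrated in the same flask (MsCl, Et3N, then DBU) to the (E)-chalcone F4.
  - Juliá–Colonna epoxidation (poly-L-leucine, urea–H2O2, DBU, THF) gives the trans-(2R,3S)-epoxy ketone F5.
  - Dilute HCl in MeOH–THF removes the MOM group, and the freed phenol opens the epoxide at the benzylic carbon with inversion to give the bis-silylated trans-dihydroflavonol F6.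
  - Buffered Bu4NF/AcOH converts F6 into 19.

**Step 11.**
- What may go wrong: the C4 cation may lose H3 irreversibly (elimination towards the enol silyl ether, which destroys C3) while its capture by water is reversible; the exchange may also stall before completion.
- Fallback, from 16 back to the route at 17: exchange of the methoxy group for a soft nucleophile under anhydrous conditions (BnSH, BF3·OEt2, CH2Cl2, −40 °C) gives the 4-benzylsulfanyl chroman F7. AgBF4 in wet THF with 2,6-lutidine then replaces the sulfur by hydroxyl in a single buffered pass, in which the alcohol cannot re-ionise.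

**Step 3.**
- What may go wrong: etherification at the geranyl-flanked phenol, or at both chelated phenols, would carry a regioisomer through the sequence.
- Fallback, from 4 back to the route at 7: a bulkier temporary group with orthogonal, non-acidic removal. TBSCl/imidazole in DMF gives the 6-O-TBS ether F8 with a stronger steric bias. Mitsunobu methylation (MeOH, PPh3, diisopropyl azodicarboxylate) gives the methyl ether F9. K2CO3 (cat.) in MeOH at 0 °C then cleaves only the aryl TBS ether ortho to the aldehyde.

**Step 7.**
- What may go wrong: over-oxidation (epoxidation of the electron-rich enol acetate by the peracid) and hydrolysis of the enol ester in the aqueous medium.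
- Fallback, from 9 back to the route at 10, forming the enol ester by acylation and not by oxidation:
  - Oxidative cleavage of the enone (K2OsO4·2H2O cat., NaIO4, 2,6-lutidine, dioxane–water) gives 4-(triisopropylsilyloxy)benzaldehyde F3.
  - Wittig reaction with the ylide from (methoxymethyl)triphenylphosphonium chloride and KN(SiMe3)2 gives the enol ether F10.
  - Aqueous formic acid in THF gives the arylacetaldehyde F11.
  - Ac2O, Et3N and 4-(dimethylamino)pyridine give the enol acetate as an E/Z mixture. 10 is separated by chromatography and the Z isomer is re-equilibrated with a trace of iodine.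

**Step 13.**
- What may go wrong: once the 4'-phenoxide forms, the basic fluoride may open ring C at O1–C2 (epimerisation at C2); the hindered C3 silyl ether may be cleaved only slowly.
- Fallback, from 18 back to the route at 19, in two acidic stages: aqueous HF in MeCN at 0 °C removes the secondary TBS ether while the aryl ethers remain, giving the bis-silylated dihydroflavonol F6. KHF2 in MeOH then cleaves the two aryl TIPS ethers under weakly acidic conditions.

## Further compounds

F1 | step 8 | 1-[3-geranyl-2-methoxy-6-(methoxymethoxy)-4-(triisopropylsilyloxy)phenyl]ethan-1-ol (racemic) | COc1c(C/C=C(\C)CCC=C(C)C)c(O[Si](C(C)C)(C(C)C)C(C)C)cc(OCOC)c1C(C)O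
F2 | step 8 | 1-[3-geranyl-2-methoxy-6-(methoxymethoxy)-4-(triisopropylsilyloxy)phenyl]ethan-1-one | COc1c(C/C=C(\C)CCC=C(C)C)c(O[Si](C(C)C)(C(C)C)C(C)C)cc(OCOC)c1C(C)=O
F3 | step 8 | 4-(triisopropylsilyloxy)benzaldehyde | O=Cc1ccc(O[Si](C(C)C)(C(C)C)C(C)C)cc1
F4 | step 8 | (E)-1-[3-geranyl-2-methoxy-6-(methoxymethoxy)-4-(triisopropylsilyloxy)phenyl]-3-[4-(triisopropylsilyloxy)phenyl]prop-2-en-1-one | COc1c(C/C=C(\C)CCC=C(C)C)c(O[Si](C(C)C)(C(C)C)C(C)C)cc(OCOC)c1C(=O)/C=C/c1ccc(O[Si](C(C)C)(C(C)C)C(C)C)cc1
F5 | step 8 | [3-geranyl-2-methoxy-6-(methoxymethoxy)-4-(triisopropylsilyloxy)phenyl]{(2R,3S)-3-[4-(triisopropylsilyloxy)phenyl]oxiran-2-yl}methanone | COc1c(C/C=C(\C)CCC=C(C)C)c(O[Si](C(C)C)(C(C)C)C(C)C)cc(OCOC)c1C(=O)[C@@H]2O[C@H]2c3ccc(O[Si](C(C)C)(C(C)C)C(C)C)cc3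
F6 | step 8 | (2R,3R)-6-geranyl-3-hydroxy-5-methoxy-7-(triisopropylsilyloxy)-2-[4-(triisopropylsilyloxy)phenyl]chroman-4-one | COc1c(C/C=C(\C)CCC=C(C)C)c(O[Si](C(C)C)(C(C)C)C(C)C)cc2c1C(=O)[C@H](O)[C@@H](c1ccc(O[Si](C(C)C)(C(C)C)C(C)C)cc1)O2
F7 | step 11 | (2R,3R)-4-(benzylsulfanyl)-3-(tert-butyldimethylsilyloxy)-6-geranyl-5-methoxy-7-(triisopropylsilyloxy)-2-[4-(triisopropylsilyloxy)phenyl]chroman, C4 epimers | COc1c(C/C=C(\C)CCC=C(C)C)c(O[Si](C(C)C)(C(C)C)C(C)C)cc2c1C(SCc1ccccc1)[C@H](O[Si](C)(C)C(C)(C)C)[C@@H](c1ccc(O[Si](C(C)C)(C(C)C)C(C)C)cc1)O2
F8 | step 3 | 6-(tert-butyldimethylsilyloxy)-3-geranyl-2-hydroxy-4-(triisopropylsilyloxy)benzaldehyde | O=Cc1c(O[Si](C)(C)C(C)(C)C)cc(O[Si](C(C)C)(C(C)C)C(C)C)c(C/C=C(\C)CCC=C(C)C)c1O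
F9 | step 3 | 6-(tert-butyldimethylsilyloxy)-3-geranyl-2-methoxy-4-(triisopropylsilyloxy)benzaldehyde | COc1c(C/C=C(\C)CCC=C(C)C)c(O[Si](C(C)C)(C(C)C)C(C)C)cc(O[Si](C)(C)C(C)(C)C)c1C=O
F10 | step 7 | triisopropyl[4-(2-methoxyethenyl)phenoxy]silane (E/Z mixture) | COC=Cc1ccc(O[Si](C(C)C)(C(C)C)C(C)C)cc1
F11 | step 7 | 2-[4-(triisopropylsilyloxy)phenyl]acetaldehyde | O=CCc1ccc(O[Si](C(C)C)(C(C)C)C(C)C)cc1
A1 | alternative 1 | (2R,3R)-1-[3-geranyl-2-methoxy-6-(methoxymethoxy)-4-(triisopropylsilyloxy)phenyl]-2,3-dihydroxy-3-[4-(triisopropylsilyloxy)phenyl]propan-1-one | COc1c(C/C=C(\C)CCC=C(C)C)c(O[Si](C(C)C)(C(C)C)C(C)C)cc(OCOC)c1C(=O)[C@H](O)[C@@H](c1ccc(O[Si](C(C)C)(C(C)C)C(C)C)cc1)O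
A2 | alternative 1 | 2-diazo-1-[3-geranyl-2-methoxy-6-(methoxymethoxy)-4-(triisopropylsilyloxy)phenyl]ethan-1-one | COc1c(C/C=C(\C)CCC=C(C)C)c(O[Si](C(C)C)(C(C)C)C(C)C)cc(OCOC)c1C(=O)C=[N+]=[N-]
A3 | alternative 1 | 4-(triisopropylsilyloxy)benzaldehyde | O=Cc1ccc(O[Si](C(C)C)(C(C)C)C(C)C)cc1
A4 | alternative 1 | water | O
A5 | alternative 2 | (E)-1-(3-geranyl-2,4,6-trihydroxyphenyl)-3-[4-(methoxymethoxy)phenyl]prop-2-en-1-one | Oc1cc(O)c(C(=O)/C=C/c2ccc(OCOC)cc2)c(O)c1C/C=C(\C)CCC=C(C)C
A6 | alternative 2 | methyl (8E)-2-geranyl-9-[4-(methoxymethoxy)phenyl]-3,5,7-trioxonon-8-enoate | COC(=O)C(C/C=C(\C)CCC=C(C)C)C(=O)CC(=O)CC(=O)/C=C/c1ccc(OCOC)cc1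
A7 | alternative 3 | 4-geranyl-3-methoxy-5-(triisopropylsilyloxy)phenol | COc1cc(O)cc(O[Si](C(C)C)(C(C)C)C(C)C)c1C/C=C(\C)CCC=C(C)C
A8 | alternative 3 | (6E)-4-diazo-2-methoxy-7,11-dimethyldodeca-1,6,10-trien-3-one | C=C(OC)C(=O)C(=[N+]=[N-])C/C=C(\C)CCC=C(C)C
A9 | alternative 3 | (ethynyloxy)triisopropylsilane | C#CO[Si](C(C)C)(C(C)C)C(C)C
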